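**Plan**

Ring labels: A = terminal 3,5-dihydroxyphenoxy ring. B carries O–A (B1), OH (B2), H (B3), O–C (B4), aryl G (B5) and OH (B6). C has C1–O–B4, C4–O–D1 and OH at C2/C6. D has D1–O–C, D2/D6–O–E and D4–OH. The two E rings are substituted like B (E1–O–D, E5–F). F and G are 2,4,6-trihydroxyphenyl rings.
Cuts, in order: the 22 O–CH3 bonds of a permethyl ether; the ether C4–O(D1); the two ethers D2/D6–O(E1); the ethers C1–O(B4) and A1–O(B1); and the biaryl bonds B5–G1 and E5–F1 (twice). All three biaryls go back to one aldehyde because B and E share one substitution pattern.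
Enabling feature: B5 lies next to the oxygen-bearing carbon B6, and G1 lies next to the oxygen-bearing carbon G2. A CH2 bridge between O(B6) and O(G2) holds the C–Br carbon B5 against the ortho C–H carbon G1, so the crowded biaryl bond forms inside one molecule while a seven-membered dibenzo-1,3-dioxepine closes.
Forward: a ring B bromide is made from 5-hydroxyvanillin and tethered to 3,5-dimethoxyphenol. The dioxepine then closes (the only ring made), the CH2 is removed and the formyl group is turned into a phenol, and this phenol is divided. One part is capped and debenzylated to the E–F phenol, two of which add to a 2,6-difluorobenzaldehyde (ring D). The other part receives ring C, ring A and an iodine at C4. Ullmann union and global demethylation finish the route.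
Stereochemistry: none to set. There is no stereocentre, and every biaryl axis carries a symmetric 2,4,6-trioxygenated ring, so the target has no atropisomers.

Key step: step 5

Remark on the chemistry: dioxepine 9 and diol 10 have an unsymmetrical ring G, so they are axially chiral and are taken as racemates. This element disappears in 11, where ring G is symmetric again.

**Step 1**
Reactants: 1 5-hydroxyvanillin (3,4-dihydroxy-5-methoxybenzaldehyde); 2 benzyl bromide
Product: 3 4-(benzyloxy)-3-hydroxy-5-methoxybenzaldehyde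
Conditions: Li2CO3, DMF, 50 °C
Reagents that add atoms: none
Why: Williamson ether synthesis made regioselective by acidity, since the 4-OH is para to the formyl group and is the only phenol ionised by Li2CO3, as known for 4-O-selective alkylation of 3,4-dihydroxybenzaldehydes.

**Step 2**
Reactants: 3 4-(benzyloxy)-3-hydroxy-5-methoxybenzaldehyde
Product: 4 4-(benzyloxy)-2-bromo-3-hydroxy-5-methoxybenzaldehyde
Conditions: Br2 (1.0 equiv), NaOAc, AcOH, 15 °C → rt
Reagents that add atoms: bromine, BrBr
Why: Electrophilic aromatic bromination directed by the free phenol, because C2 is ortho to the 3-OH and para to the 5-OMe (the ortho-to-hydroxyl preference known for isovanillin), while one equivalent of Br2 and the acetate buffer should hold back attack at C6 and loss of the benzyl group.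

**Step 3**
Reactants: 4 4-(benzyloxy)-2-bromo-3-hydroxy-5-methoxybenzaldehyde
Product: 5 4-(benzyloxy)-2-bromo-5-methoxy-3-[(methylsulfanyl)methoxy]benzaldehyde
Conditions: NaH, DMF, 0 °C; MeSCH2Cl, NaI (cat.), 0 °C → rt
Reagents that add atoms: chloromethyl methyl sulfide, CSCCl
Why: Williamson alkylation of the hindered phenoxide with a small, very reactive alpha-chloro sulfide should give the O,S-acetal (methylthiomethyl ether), the usual precursor of an aryl chloromethyl ether.

**Step 4**
Reactants: 5 4-(benzyloxy)-2-bromo-5-methoxy-3-[(methylsulfanyl)methoxy]benzaldehyde; 6 3,5-dimethoxyphenol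
Product: 8 4-(benzyloxy)-2-bromo-3-[(3,5-dimethoxyphenoxy)methoxy]-5-methoxybenzaldehyde, via chloromethyl ether 7 (not isolated)
Conditions: SO2Cl2, CH2Cl2, 0 °C, then evaporation of volatiles; 6, NaH, DMF, 0 °C → rt
Reagents that add atoms: sulfuryl chloride, O=S(=O)(Cl)Cl (its chlorine stays only in 7)
Why: Chlorinolysis of the O,S-acetal followed by a Williamson reaction, in which the hard chloromethyl ether O-alkylates the sodium phenoxide of 6; placing the chloride on the electron-poor, almost fully substituted ring B rather than on the dimethoxyphenyl ring avoids ring chlorination and self-alkylation.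

**Step 5**
Reactants: 8 4-(benzyloxy)-2-bromo-3-[(3,5-dimethoxyphenoxy)methoxy]-5-methoxybenzaldehyde
Product: 9 4-(benzyloxy)-3,9,11-trimethoxydibenzo[d,f][1,3]dioxepine-1-carbaldehyde
Conditions: Pd(OAc)2 (10 mol %), PCy3·HBF4 (20 mol %), PivOH (30 mol %), K2CO3, DMA, 120 °C, Ar
Reagents that add atoms: none
Why: Pd(OAc)2 is reduced in the flask to a zerovalent palladium–PCy3 species that inserts into the ring B C–Br bond, which the neighbouring formyl group renders electron-poor; pivalate then takes the place of bromide on divalent palladium and removes the hydrogen ortho to the tether oxygen by concerted metalation–deprotonation, and reductive elimination from the eight-membered diaryl palladacycle joins B5 to G1. The closest known reaction type is the palladium-catalysed intramolecular direct arylation of aryl halides onto arenes held by ether, amide or acetal links, routine for six-membered rings and documented, though rarer, for seven-membered rings. The one new ring, the 1,3-dioxepine, closes by aryl–aryl bond formation between two sp2 carbons already connected through C–O–CH2–O–C, and the gauche preference of the O–CH2–O unit folds the two arenes over each other before metalation. No stereocentre arises; only a racemic biaryl twist is created, and it loses its meaning at 11. The selectivity needed is positional: on the phenoxy ring only the two CH groups ortho to the bridging oxygen can reach the metal and they are related by symmetry, whereas the CH between the methoxy groups lies out of range, and on ring B the benzyl ether is meta to the bromide so that its phenyl ring cannot cyclise. Because both partners sit in one molecule, a biaryl with four ortho substituents should form under conditions where the intermolecular coupling would be slow.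

**Step 6**
Reactants: 9 4-(benzyloxy)-3,9,11-trimethoxydibenzo[d,f][1,3]dioxepine-1-carbaldehyde
Product: 10 4-(benzyloxy)-3-hydroxy-2-(2-hydroxy-4,6-dimethoxyphenyl)-5-methoxybenzaldehyde
Conditions: HCl (3 M in MeOH), THF, 60 °C, dimethoxymethane distilled off; then 1 M aq HCl–THF, rt
Reagents that add atoms: none
Why: Acid-catalysed transacetalisation, in which protonation opens the twisted diaryl formaldehyde acetal to an aryl methoxymethyl ether that methanol cleaves like any phenol MOM ether; the CH2 unit leaves as volatile dimethoxymethane and so cannot alkylate ring G, and the aqueous acid wash returns any acetal of the formyl group to the aldehyde.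

**Step 7**
Reactants: 10 4-(benzyloxy)-3-hydroxy-2-(2-hydroxy-4,6-dimethoxyphenyl)-5-methoxybenzaldehyde
Product: 11 4-(benzyloxy)-3,5-dimethoxy-2-(2,4,6-trimethoxyphenyl)benzaldehyde
Conditions: MeI, K2CO3, DMF, rt → 40 °C
Reagents that add atoms: iodomethane, CI
Why: Double Williamson methylation of the two phenoxides, in which base also opens any lactol tautomer between the ring G phenol and the formyl group, because the phenoxide is the species that is alkylated.

**Step 8**
Reactants: 11 4-(benzyloxy)-3,5-dimethoxy-2-(2,4,6-trimethoxyphenyl)benzaldehyde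
Product: 13 4-(benzyloxy)-3,5-dimethoxy-2-(2,4,6-trimethoxyphenyl)phenol, via aryl formate 12 (not isolated)
Conditions: mCPBA, CH2Cl2, 0 °C → rt, aq NaHCO3 wash; K2CO3 (cat.), MeOH, rt
Reagents that add atoms: 3-chloroperoxybenzoic acid, O=C(OO)c1cccc(Cl)c1
Why: Baeyer–Villiger oxidation with a Dakin-type outcome, since the aryl group bearing a para alkoxy substituent migrates in preference to hydrogen (as for 3,4,5-trialkoxybenzaldehydes) and mild methanolysis of the formate frees the B4/E4 phenol.

**Step 9**
Reactants: 13 4-(benzyloxy)-3,5-dimethoxy-2-(2,4,6-trimethoxyphenyl)phenol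
Product: 14 3-(benzyloxy)-2,2',4,4',6,6'-hexamethoxybiphenyl
Conditions: MeI, K2CO3, acetone, reflux
Reagents that add atoms: iodomethane, CI
Why: Williamson methylation caps the oxygen that stays a free hydroxyl (E4) in the two E rings.

**Step 10**
Reactants: 14 3-(benzyloxy)-2,2',4,4',6,6'-hexamethoxybiphenyl
Product: 15 2,2',4,4',6,6'-hexamethoxybiphenyl-3-ol
Conditions: H2 (1 atm), 10% Pd/C, EtOAc–MeOH, rt
Reagents that add atoms: none
Why: Catalytic hydrogenolysis of the only benzylic C–O bond should free the E1 phenol, with no reducible group left in the molecule.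

**Step 11**
Reactants: 15 2,2',4,4',6,6'-hexamethoxybiphenyl-3-ol (2.2 equiv); 16 2,6-difluoro-4-methoxybenzaldehyde
Product: 18 2,6-bis[(2,2',4,4',6,6'-hexamethoxybiphenyl-3-yl)oxy]-4-methoxybenzaldehyde, via monoether 17 (not isolated)
Conditions: Cs2CO3, DMSO, 110 °C
Reagents that add atoms: none
Why: Two successive nucleophilic aromatic substitutions (SNAr), in which each fluorine is ortho to the formyl group that stabilises the Meisenheimer adduct, the methoxy group is meta to both C–F carbons and does not deactivate them, and caesium 2,6-dimethoxyphenoxides are competent nucleophiles for ortho-fluorobenzaldehydes.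

**Step 12**
Reactants: 18 2,6-bis[(2,2',4,4',6,6'-hexamethoxybiphenyl-3-yl)oxy]-4-methoxybenzaldehyde
Product: 20 2,6-bis[(2,2',4,4',6,6'-hexamethoxybiphenyl-3-yl)oxy]-4-methoxyphenol, via aryl formate 19 (not isolated)
Conditions: mCPBA, CH2Cl2, 0 °C → rt, aq NaHCO3 wash; K2CO3 (cat.), MeOH, rt, Ar
Reagents that add atoms: 3-chloroperoxybenzoic acid, O=C(OO)c1cccc(Cl)c1
Why: Baeyer–Villiger oxidation of a 2,4,6-trioxygenated benzaldehyde, a substrate class in which aryl migration is fast, turns the group that activated the SNAr into the D1 oxygen.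

**Step 13**
Reactants: 13 4-(benzyloxy)-3,5-dimethoxy-2-(2,4,6-trimethoxyphenyl)phenol; 21 2-iodo-1,3-dimethoxybenzene (2 equiv)
Product: 22 3-(benzyloxy)-6-(2,6-dimethoxyphenoxy)-2,2',4,4',6'-pentamethoxybiphenyl
Conditions: CuI (20 mol %), picolinic acid (40 mol %), K3PO4, DMSO, 100 °C, Ar
Reagents that add atoms: none
Why: Ullmann ether synthesis with a ligand system suited to ortho-substituted partners, run early in this branch with the cheap iodide in excess so that the slow reaction of the doubly flanked C–I bond can be pushed.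

**Step 14**
Reactants: 22 3-(benzyloxy)-6-(2,6-dimethoxyphenoxy)-2,2',4,4',6'-pentamethoxybiphenyl
Product: 23 6-(2,6-dimethoxyphenoxy)-2,2',4,4',6'-pentamethoxybiphenyl-3-ol
Conditions: H2 (1 atm), 10% Pd/C, EtOAc–MeOH, rt
Reagents that add atoms: none
Why: Catalytic hydrogenolysis of the benzyl ether frees the B1 phenol, while aryl methyl ethers and diaryl ethers are inert.

**Step 15**
Reactants: 23 6-(2,6-dimethoxyphenoxy)-2,2',4,4',6'-pentamethoxybiphenyl-3-ol; 24 1-iodo-3,5-dimethoxybenzene (1.5 equiv)
Product: 25 6-(2,6-dimethoxyphenoxy)-3-(3,5-dimethoxyphenoxy)-2,2',4,4',6'-pentamethoxybiphenyl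
Conditions: CuI (10 mol %), picolinic acid (20 mol %), K3PO4, DMSO, 90 °C, Ar
Reagents that add atoms: none
Why: Ullmann ether synthesis in its favourable sense, a 2,6-dimethoxyphenol with an aryl iodide free of ortho substituents, kept under argon because the phenol is a hydroquinone monoether.

**Step 16**
Reactants: 25 6-(2,6-dimethoxyphenoxy)-3-(3,5-dimethoxyphenoxy)-2,2',4,4',6'-pentamethoxybiphenyl
Product: 27 6-(4-iodo-2,6-dimethoxyphenoxy)-3-(3,5-dimethoxyphenoxy)-2,2',4,4',6'-pentamethoxybiphenyl, via pinacol boronate 26 (not isolated)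
Conditions: [Ir(OMe)(cod)]2 (2 mol %), dtbpy (4 mol %), B2pin2, THF, 80 °C; evaporation; CuI (10 mol %), 1,10-phenanthroline (20 mol %), KI, MeOH–THF–H2O, air, 80 °C
Reagents that add atoms: bis(pinacolato)diboron, CC1(C)OB(OC1(C)C)B1OC(C)(C)C(C)(C)O1 (its boryl group stays only in 26); potassium iodide, [K+].[I-]
Why: Sterically controlled iridium-catalysed C–H borylation followed by copper-catalysed iododeboronation, since C4 of ring C is the only aromatic CH of 25 without an ortho substituent (all CH of rings A, B and G lie between two oxygen substituents) and iodide is delivered through copper, so no electrophilic iodine meets the electron-rich rings.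

**Step 17**
Reactants: 27 6-(4-iodo-2,6-dimethoxyphenoxy)-3-(3,5-dimethoxyphenoxy)-2,2',4,4',6'-pentamethoxybiphenyl; 20 2,6-bis[(2,2',4,4',6,6'-hexamethoxybiphenyl-3-yl)oxy]-4-methoxyphenol
Product: 28 docosa-O-methyl ether of the target (all 22 hydroxyl groups as OMe)
Conditions: CuI (30 mol %), picolinic acid (60 mol %), K3PO4, DMSO, 100 °C, Ar
Reagents that add atoms: none
Why: Ullmann ether synthesis with the steric load placed on the phenoxide, which copper tolerates better than a flanked halide, while the C4 iodide has hydrogen on both sides.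

**Step 18**
Reactants: 28 docosa-O-methyl ether of the target
Product: 29 CNP0117322.0 (target)
Conditions: BBr3 (excess), CH2Cl2, −78 °C → rt, Ar; then ice–water; Sephadex LH-20 under Ar
Reagents that add atoms: none
Why: Lewis-acid ether cleavage, in which BBr3 binds each methoxy oxygen and bromide attacks the methyl carbon in an SN2 step, whereas diaryl ether and biaryl bonds offer no sp3 carbon and should persist.

**Compound list**

1 | 5-hydroxyvanillin | O=Cc1cc(O)c(O)c(OC)c1 | starting material
2 | benzyl bromide | BrCc1ccccc1 | starting material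
3 | 4-(benzyloxy)-3-hydroxy-5-methoxybenzaldehyde | O=Cc1cc(O)c(OCc2ccccc2)c(OC)c1 | intermediate
4 | 4-(benzyloxy)-2-bromo-3-hydroxy-5-methoxybenzaldehyde | O=Cc1cc(OC)c(OCc2ccccc2)c(O)c1Br | intermediate
5 | 4-(benzyloxy)-2-bromo-5-methoxy-3-[(methylsulfanyl)methoxy]benzaldehyde | O=Cc1cc(OC)c(OCc2ccccc2)c(OCSC)c1Br | intermediate
6 | 3,5-dimethoxyphenol | COc1cc(O)cc(OC)c1 | starting material
7 | 4-(benzyloxy)-2-bromo-3-(chloromethoxy)-5-methoxybenzaldehyde | O=Cc1cc(OC)c(OCc2ccccc2)c(OCCl)c1Br | intermediate
8 | 4-(benzyloxy)-2-bromo-3-[(3,5-dimethoxyphenoxy)methoxy]-5-methoxybenzaldehyde | O=Cc1cc(OC)c(OCc2ccccc2)c(OCOc2cc(OC)cc(OC)c2)c1Br | intermediate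
9 | 4-(benzyloxy)-3,9,11-trimethoxydibenzo[d,f][1,3]dioxepine-1-carbaldehyde | O=Cc1cc(OC)c(OCc2ccccc2)c2OCOc3cc(OC)cc(OC)c3-c12 | intermediate
10 | 4-(benzyloxy)-3-hydroxy-2-(2-hydroxy-4,6-dimethoxyphenyl)-5-methoxybenzaldehyde | O=Cc1cc(OC)c(OCc2ccccc2)c(O)c1-c1c(O)cc(OC)cc1OC | intermediate
11 | 4-(benzyloxy)-3,5-dimethoxy-2-(2,4,6-trimethoxyphenyl)benzaldehyde | O=Cc1cc(OC)c(OCc2ccccc2)c(OC)c1-c1c(OC)cc(OC)cc1OC | intermediate
12 | 4-(benzyloxy)-3,5-dimethoxy-2-(2,4,6-trimethoxyphenyl)phenyl formate | O=COc1cc(OC)c(OCc2ccccc2)c(OC)c1-c1c(OC)cc(OC)cc1OC | intermediate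
13 | 4-(benzyloxy)-3,5-dimethoxy-2-(2,4,6-trimethoxyphenyl)phenol | Oc1cc(OC)c(OCc2ccccc2)c(OC)c1-c1c(OC)cc(OC)cc1OC | intermediate
14 | 3-(benzyloxy)-2,2',4,4',6,6'-hexamethoxybiphenyl | COc1cc(OC)c(OCc2ccccc2)c(OC)c1-c1c(OC)cc(OC)cc1OC | intermediate
15 | 2,2',4,4',6,6'-hexamethoxybiphenyl-3-ol | COc1cc(OC)c(O)c(OC)c1-c1c(OC)cc(OC)cc1OC | intermediate
16 | 2,6-difluoro-4-methoxybenzaldehyde | O=Cc1c(F)cc(OC)cc1F | starting material
17 | 2-fluoro-6-[(2,2',4,4',6,6'-hexamethoxybiphenyl-3-yl)oxy]-4-methoxybenzaldehyde | O=Cc1c(F)cc(OC)cc1Oc1c(OC)cc(OC)c(-c2c(OC)cc(OC)cc2OC)c1OC | intermediate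
18 | 2,6-bis[(2,2',4,4',6,6'-hexamethoxybiphenyl-3-yl)oxy]-4-methoxybenzaldehyde | O=Cc1c(Oc2c(OC)cc(OC)c(-c3c(OC)cc(OC)cc3OC)c2OC)cc(OC)cc1Oc1c(OC)cc(OC)c(-c2c(OC)cc(OC)cc2OC)c1OC | intermediate
19 | 2,6-bis[(2,2',4,4',6,6'-hexamethoxybiphenyl-3-yl)oxy]-4-methoxyphenyl formate | O=COc1c(Oc2c(OC)cc(OC)c(-c3c(OC)cc(OC)cc3OC)c2OC)cc(OC)cc1Oc1c(OC)cc(OC)c(-c2c(OC)cc(OC)cc2OC)c1OC | intermediate
20 | 2,6-bis[(2,2',4,4',6,6'-hexamethoxybiphenyl-3-yl)oxy]-4-methoxyphenol | Oc1c(Oc2c(OC)cc(OC)c(-c3c(OC)cc(OC)cc3OC)c2OC)cc(OC)cc1Oc1c(OC)cc(OC)c(-c2c(OC)cc(OC)cc2OC)c1OC | intermediate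
21 | 2-iodo-1,3-dimethoxybenzene | COc1cccc(OC)c1I | starting material
22 | 3-(benzyloxy)-6-(2,6-dimethoxyphenoxy)-2,2',4,4',6'-pentamethoxybiphenyl | COc1cccc(OC)c1Oc1cc(OC)c(OCc2ccccc2)c(OC)c1-c1c(OC)cc(OC)cc1OC | intermediate
23 | 6-(2,6-dimethoxyphenoxy)-2,2',4,4',6'-pentamethoxybiphenyl-3-ol | COc1cccc(OC)c1Oc1cc(OC)c(O)c(OC)c1-c1c(OC)cc(OC)cc1OC | intermediate
24 | 1-iodo-3,5-dimethoxybenzene | COc1cc(I)cc(OC)c1 | starting material
25 | 6-(2,6-dimethoxyphenoxy)-3-(3,5-dimethoxyphenoxy)-2,2',4,4',6'-pentamethoxybiphenyl | COc1cc(OC)cc(Oc2c(OC)cc(Oc3c(OC)cccc3OC)c(-c3c(OC)cc(OC)cc3OC)c2OC)c1 | intermediate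
26 | pinacol boronate of 25 at C4 of ring C | COc1cc(OC)cc(Oc2c(OC)cc(Oc3c(OC)cc(B4OC(C)(C)C(C)(C)O4)cc3OC)c(-c3c(OC)cc(OC)cc3OC)c2OC)c1 | intermediate
27 | 6-(4-iodo-2,6-dimethoxyphenoxy)-3-(3,5-dimethoxyphenoxy)-2,2',4,4',6'-pentamethoxybiphenyl | COc1cc(OC)cc(Oc2c(OC)cc(Oc3c(OC)cc(I)cc3OC)c(-c3c(OC)cc(OC)cc3OC)c2OC)c1 | intermediate
28 | docosa-O-methyl ether of the target | COc1cc(OC)cc(Oc2c(OC)cc(Oc3c(OC)cc(Oc4c(Oc5c(OC)cc(OC)c(-c6c(OC)cc(OC)cc6OC)c5OC)cc(OC)cc4Oc4c(OC)cc(OC)c(-c5c(OC)cc(OC)cc5OC)c4OC)cc3OC)c(-c3c(OC)cc(OC)cc3OC)c2OC)c1 | intermediate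
29 | CNP0117322.0 | Oc1cc(O)cc(Oc2c(O)cc(Oc3c(O)cc(Oc4c(Oc5c(O)cc(O)c(-c6c(O)cc(O)cc6O)c5O)cc(O)cc4Oc4c(O)cc(O)c(-c5c(O)cc(O)cc5O)c4O)cc3O)c(-c3c(O)cc(O)cc3O)c2O)c1 | target

**Step count and risks**

Total step count: 18.
Longest linear sequence: 14 steps (steps 1–8, then either 9–12 or 13–16, then 17–18).

The three steps most likely to fail are these.

**Step 5.** Metalation within the crowded eight-membered palladacycle may be slower than hydrodebromination of the aryl palladium species, or the acetal may break down thermally before the ring closes. In that case the B5–G1 bond would be made between two separate molecules.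
- The fallback sets out from bromophenol 4. Methylation (MeI, K2CO3, DMF) should give 4-(benzyloxy)-2-bromo-3,5-dimethoxybenzaldehyde F1.
- Suzuki–Miyaura coupling of this bromide with commercial 2,4,6-trimethoxyphenylboronic acid (Pd(OAc)2, SPhos, K3PO4, toluene, 100 °C) comes back to the route at aldehyde 11.

**Step 13.** Copper may engage the doubly ortho-substituted, electron-rich C–I bond so slowly that reduction of the iodide and stalled conversion dominate. The fallback uses an activated electrophile and then removes the activator.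
- It sets out from phenol 13. Copper-assisted displacement on commercial 4-bromo-3,5-dimethoxybenzaldehyde (CuI, N,N-dimethylglycine, Cs2CO3, dioxane, 100 °C) is accelerated by the para formyl group. It should give 4-[4-(benzyloxy)-3,5-dimethoxy-2-(2,4,6-trimethoxyphenyl)phenoxy]-3,5-dimethoxybenzaldehyde F2.
- Catalytic Tsuji–Wilkinson decarbonylation ([RhCl(cod)]2, dppp, diglyme, 160 °C) comes back to the route at ether 22.

**Step 17.** The large phenoxide, flanked by two aryloxy groups, may bind and couple too slowly, leaving time for hydrodeiodination of one partner and oxidative decay of the other at 100 °C. The fallback changes the ring C partner from an electrophile to a boron nucleophile and works at room temperature.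
- It sets out from boronate 26, isolated after the first half of step 16. Oxidative removal of pinacol (NaIO4, NH4OAc, acetone–H2O) should give {4-[(3-(3,5-dimethoxyphenoxy)-2,2',4,4',6'-pentamethoxybiphenyl-6-yl)oxy]-3,5-dimethoxyphenyl}boronic acid F3.
- Chan–Lam coupling with phenol 20 (Cu(OAc)2, pyridine, 4 Å molecular sieves, CH2Cl2, dry air, rt) comes back to the route at permethyl ether 28.

**Further compounds**

F1 | step 5 | 4-(benzyloxy)-2-bromo-3,5-dimethoxybenzaldehyde | O=Cc1cc(OC)c(OCc2ccccc2)c(OC)c1Br
F2 | step 13 | 4-[4-(benzyloxy)-3,5-dimethoxy-2-(2,4,6-trimethoxyphenyl)phenoxy]-3,5-dimethoxybenzaldehyde | O=Cc1cc(OC)c(Oc2cc(OC)c(OCc3ccccc3)c(OC)c2-c2c(OC)cc(OC)cc2OC)c(OC)c1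
F3 | step 17 | {4-[(3-(3,5-dimethoxyphenoxy)-2,2',4,4',6'-pentamethoxybiphenyl-6-yl)oxy]-3,5-dimethoxyphenyl}boronic acid | COc1cc(OC)cc(Oc2c(OC)cc(Oc3c(OC)cc(B(O)O)cc3OC)c(-c3c(OC)cc(OC)cc3OC)c2OC)c1
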